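**Retrosynthetic overview**

1. Isobutylshikonin is reached from its 5,8-bis(methoxymethyl) ether (acetal cleavage with MgBr2), and that quinone from a 4-methoxy-1-naphthol (oxidation with (NH4)2Ce(NO3)6).
2. The strategy rests on ring B (C1, C2, C3, C4, C4a, C8a): para oxygens on C1 and C4, the side chain on C2 and hydrogen on C3 mark it as a hydroquinone monoether ring. It is cut at C3–C4, C1–C2 and C1–C8a into an aryl(methoxy)carbene carbon (C4), one CO (C1) and a terminal alkyne (C2, C3).
3. Carbene partner: hydroquinone, bis(methoxymethyl) ether, ortho-lithiation, Cr(CO)6, Me3OBF4; ring A (C4a, C5, C6, C7, C8, C8a) is the bought hydroquinone ring.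
4. Alkyne partner: 4-methylpent-3-enoic acid, Weinreb amide, silyl ynone, Noyori transfer hydrogenation to the (R)-carbinol, desilylation, isobutyrate; the propargylic carbon is the only stereocenter.
5. Ring order: ring A from the start, ring B by chromium-mediated benzannulation in step 8; no other ring is formed.

Key step: step 8

Assumption: the name is read as the 2-methylpropanoate (isobutyrate) ester of (R)-shikonin, as the SMILES shows; naphthalene numbering is used, with the side chain on C2 of the quinone ring.

**Route**

Step 1
Reactants: 1 hydroquinone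
Product: 3 1,4-bis(methoxymethoxy)benzene, via disodium benzene-1,4-diolate 2 (not isolated)
Conditions: NaH, DMF, 0 °C; MOMCl, 0 °C to rt
Reagents that add atoms: chloromethyl methyl ether (MOMCl), COCCl
Why: Williamson etherification, in which the bisphenoxide 2 is alkylated at oxygen by the reactive α-chloro ether; the two acetal ethers then serve as protection and as ortho-directing groups.

Step 2
Reactants: 3 1,4-bis(methoxymethoxy)benzene; 4 chromium hexacarbonyl
Product: 7 pentacarbonyl[(2,5-bis(methoxymethoxy)phenyl)(methoxy)methylidene]chromium, via [2,5-bis(methoxymethoxy)phenyl]lithium 5 (not isolated), via lithium acylpentacarbonylchromate 6 (not isolated)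
Conditions: n-BuLi, TMEDA, THF, 0 °C; Cr(CO)6, Et2O, 0 °C to rt; solvent exchange, Me3OBF4, CH2Cl2, 0 °C; aq. NaHCO3
Reagents that add atoms: trimethyloxonium tetrafluoroborate, C[O+](C)C.F[B-](F)(F)F
Why: Directed ortho-metalation followed by the Fischer carbene synthesis, in which the acetal oxygen guides n-BuLi to an adjacent ring carbon (all four are equivalent), aryllithium 5 adds to a CO ligand of zerovalent chromium to give acylchromate 6, and O-methylation by the oxonium salt gives the carbene complex.

Step 3
Reactants: 8 4-methylpent-3-enoic acid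
Product: 10 N-methoxy-N,4-dimethylpent-3-enamide, via 1-(4-methylpent-3-enoyl)imidazole 9 (not isolated)
Conditions: CDI, CH2Cl2, 0 °C to rt; MeNHOMe·HCl, rt
Reagents that add atoms: N,O-dimethylhydroxylamine hydrochloride, CNOC.Cl
Why: Amide formation through an acylimidazole (carbonyldiimidazole coupling) is close to neutral, so the β,γ-alkene should not move into conjugation with the carbonyl.

Step 4
Reactants: 10 N-methoxy-N,4-dimethylpent-3-enamide; 11 ethynyltrimethylsilane
Product: 14 6-methyl-1-(trimethylsilyl)hept-5-en-1-yn-3-one, via lithium (trimethylsilyl)acetylide 12 (not isolated), via lithium hemiaminal alkoxide 13 (not isolated)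
Conditions: 11, n-BuLi, THF, −78 °C; 10, −78 to −20 °C; inverse quench into cold aq. NH4Cl
Reagents that add atoms: none
Why: Weinreb ketone synthesis, in which acetylide 12 adds once and the lithium chelate 13 keeps the carbonyl masked until the cold quench, which prevents over-addition and keeps the doubly activated CH2 of the ynone away from base.

Step 5
Reactants: 14 6-methyl-1-(trimethylsilyl)hept-5-en-1-yn-3-one
Product: 15 (R)-6-methyl-1-(trimethylsilyl)hept-5-en-1-yn-3-ol
Conditions: Ru[(R,R)-TsNCH(Ph)CH(Ph)NH](η6-p-cymene) (1–2 mol%), i-PrOH, rt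
Reagents that add atoms: none
Why: Noyori asymmetric transfer hydrogenation of an alkynyl ketone, in which hydride on divalent ruthenium and the proton on nitrogen are delivered through a six-membered transition state with the alkynyl group in the place an aryl group takes in aryl ketone reductions, so the (R,R)-ligand should give the (R)-carbinol, while the base-free medium leaves the alkyne, the alkene and the β,γ-position untouched.

Step 6
Reactants: 15 (R)-6-methyl-1-(trimethylsilyl)hept-5-en-1-yn-3-ol
Product: 16 (R)-6-methylhept-5-en-1-yn-3-ol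
Conditions: K2CO3 (cat.), MeOH, 0 °C to rt
Reagents that add atoms: none
Why: Methoxide-catalysed protodesilylation of the alkynylsilane cleaves only the C(sp)–Si bond and leaves the carbinol stereocenter untouched.

Step 7
Reactants: 16 (R)-6-methylhept-5-en-1-yn-3-ol
Product: 17 (R)-6-methylhept-5-en-1-yn-3-yl 2-methylpropanoate
Conditions: (i-PrCO)2O, Et3N, DMAP (cat.), CH2Cl2, 0 °C to rt
Reagents that add atoms: isobutyric anhydride, CC(C)C(=O)OC(=O)C(C)C
Why: DMAP-catalysed acylation takes place at oxygen without breaking the C–O bond of the carbinol, so the (R)-configuration is retained.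

Step 8
Reactants: 7 pentacarbonyl[(2,5-bis(methoxymethoxy)phenyl)(methoxy)methylidene]chromium; 17 (R)-6-methylhept-5-en-1-yn-3-yl 2-methylpropanoate
Product: 19 (R)-1-[1-hydroxy-4-methoxy-5,8-bis(methoxymethoxy)naphthalen-2-yl]-4-methylpent-3-en-1-yl 2-methylpropanoate, via tricarbonyl(naphthol)chromium complex 18 (not isolated)
Conditions: 7 (1.3 equiv), 17 (1 equiv), degassed THF (0.05 M), 50 °C, Ar; then air, Et2O, ambient light, rt; filtration through silica; crude 19 used at once
Reagents that add atoms: none
Why: Thermal loss of one CO from 7 frees a site for the terminal alkyne of 17, which inserts into the Cr=C bond to a vinylcarbene; CO insertion gives a chromium-bound vinylketene that undergoes six-electron electrocyclization onto the aryl ring and tautomerizes to the tricarbonylchromium-bound naphthol 18, from which air releases 19. This is the Dötz benzannulation of an aryl(alkoxy)carbene complex with a terminal alkyne, a known reaction type that tolerates oxygen substituents at the propargylic carbon. Ring B is closed as a six-membered carbocycle by electrocyclic formation of C1–C8a at the only ortho carbon of the aryl group that carries hydrogen, after C3–C4 and C1–C2 have been made by the alkyne and CO insertions. No stereocenter is created; the propargylic stereocenter of 17 lies outside the reacting π-system and neutral THF at 50 °C gives no driving force for ionization of its C–O bond. The step needs naphthol formation over indene, furan and cyclobutenone by-products, which an aryl carbene in the donor solvent THF at moderate temperature and low alkyne concentration favours, and it needs the side chain next to the CO-derived carbon, which the steric bias of a terminal alkyne secures and which step 9 makes immaterial because both regioisomers give the same quinone. The remote trisubstituted alkene cannot trap the vinylcarbene, since cyclopropanation would have to form a bicyclo[2.1.0]pentane.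

Step 9
Reactants: 19 (R)-1-[1-hydroxy-4-methoxy-5,8-bis(methoxymethoxy)naphthalen-2-yl]-4-methylpent-3-en-1-yl 2-methylpropanoate
Product: 20 (R)-1-[5,8-bis(methoxymethoxy)-1,4-dioxo-1,4-dihydronaphthalen-2-yl]-4-methylpent-3-en-1-yl 2-methylpropanoate
Conditions: (NH4)2Ce(NO3)6 (2.2–2.5 equiv), MeCN/H2O, 0 °C, short contact
Reagents that add atoms: water, O
Why: Oxidative demethylation of a hydroquinone monomethyl ether by tetravalent cerium, in which two one-electron oxidations of the free naphthol ring give an oxocarbenium ion at C4 that takes up water and loses methanol, while the acetal-protected ring A is less electron-rich and is deactivated further once the quinone has formed.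

Step 10
Reactants: 20 (R)-1-[5,8-bis(methoxymethoxy)-1,4-dioxo-1,4-dihydronaphthalen-2-yl]-4-methylpent-3-en-1-yl 2-methylpropanoate
Product: 21 isobutylshikonin
Conditions: MgBr2·OEt2, Et2O/CH2Cl2, 0 °C to rt; aq. NH4Cl
Reagents that add atoms: none
Why: Chelation-assisted Lewis acid cleavage of aryl methoxymethyl ethers, in which MgBr2 bridges each quinone carbonyl and its peri acetal oxygen, bromide opens the acetal and work-up frees the phenols, under conditions mild enough to leave the ester, the trisubstituted alkene and the stereocenter as they are.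

**Compound list**

1 | hydroquinone | Oc1ccc(O)cc1 | starting material
2 | disodium benzene-1,4-diolate | [Na+].[Na+].[O-]c1ccc([O-])cc1 | intermediate (not isolated)
3 | 1,4-bis(methoxymethoxy)benzene | COCOc1ccc(OCOC)cc1 | intermediate
4 | chromium hexacarbonyl | O=C=[Cr](=C=O)(=C=O)(=C=O)(=C=O)=C=O | starting material
5 | [2,5-bis(methoxymethoxy)phenyl]lithium | [Li]c1cc(OCOC)ccc1OCOC | intermediate (not isolated)
6 | lithium pentacarbonyl[(2,5-bis(methoxymethoxy)phenyl)(oxido)methylidene]chromate | [Li+].[O-]C(c1cc(OCOC)ccc1OCOC)=[Cr](=C=O)(=C=O)(=C=O)(=C=O)=C=O | intermediate (not isolated)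
7 | pentacarbonyl[(2,5-bis(methoxymethoxy)phenyl)(methoxy)methylidene]chromium | COC(c1cc(OCOC)ccc1OCOC)=[Cr](=C=O)(=C=O)(=C=O)(=C=O)=C=O | intermediate
8 | 4-methylpent-3-enoic acid | CC(C)=CCC(O)=O | starting material
9 | 1-(4-methylpent-3-enoyl)imidazole | CC(C)=CCC(=O)n1ccnc1 | intermediate (not isolated)
10 | N-methoxy-N,4-dimethylpent-3-enamide | CC(C)=CCC(=O)N(C)OC | intermediate
11 | ethynyltrimethylsilane | C#C[Si](C)(C)C | starting material
12 | lithium (trimethylsilyl)acetylide | [Li]C#C[Si](C)(C)C | intermediate (not isolated)
13 | lithium 3-[methoxy(methyl)amino]-6-methyl-1-(trimethylsilyl)hept-5-en-1-yn-3-olate | [Li+].[O-]C(CC=C(C)C)(C#C[Si](C)(C)C)N(C)OC | intermediate (not isolated)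
14 | 6-methyl-1-(trimethylsilyl)hept-5-en-1-yn-3-one | CC(C)=CCC(=O)C#C[Si](C)(C)C | intermediate
15 | (R)-6-methyl-1-(trimethylsilyl)hept-5-en-1-yn-3-ol | CC(C)=CC[C@@H](O)C#C[Si](C)(C)C | intermediate
16 | (R)-6-methylhept-5-en-1-yn-3-ol | CC(C)=CC[C@@H](O)C#C | intermediate
17 | (R)-6-methylhept-5-en-1-yn-3-yl 2-methylpropanoate | CC(C)=CC[C@@H](OC(=O)C(C)C)C#C | intermediate
18 | tricarbonylchromium complex of naphthol 19, chromium η6-bound to ring B, drawn as ligand and Cr(CO)3 fragment, mixture of planar diastereomers | CC(C)=CC[C@@H](OC(=O)C(C)C)c1cc(OC)c2c(OCOC)ccc(OCOC)c2c1O.O=C=[Cr](=C=O)=C=O | intermediate (not isolated)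
19 | (R)-1-[1-hydroxy-4-methoxy-5,8-bis(methoxymethoxy)naphthalen-2-yl]-4-methylpent-3-en-1-yl 2-methylpropanoate | CC(C)=CC[C@@H](OC(=O)C(C)C)c1cc(OC)c2c(OCOC)ccc(OCOC)c2c1O | intermediate
20 | (R)-1-[5,8-bis(methoxymethoxy)-1,4-dioxo-1,4-dihydronaphthalen-2-yl]-4-methylpent-3-en-1-yl 2-methylpropanoate | CC(C)=CC[C@@H](OC(=O)C(C)C)C1=CC(=O)c2c(OCOC)ccc(OCOC)c2C1=O | intermediate
21 | isobutylshikonin, (R)-1-(5,8-dihydroxy-1,4-dioxo-1,4-dihydronaphthalen-2-yl)-4-methylpent-3-en-1-yl 2-methylpropanoate | CC(C)=CC[C@@H](OC(=O)C(C)C)C1=CC(=O)c2c(O)ccc(O)c2C1=O | target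

**Step count**

Total step count: 10
Longest linear sequence: 8 steps (steps 3 to 10, from 4-methylpent-3-enoic acid)

**Steps most likely to fail**

Step 8. The ester may ionize at the electron-rich naphthol stage to an ortho-quinone methide, its acyl group may shift to the new naphthol oxygen, or the chromium intermediates may be diverted from CO insertion into indene or cyclobutenone formation. The fallback brings the acyl group in after ring B. It sets out from 16: TBSCl, imidazole, DMF should give the silyl ether F1, a propargylic silyl ether of the kind established in this benzannulation. Heating F1 with 7 under the conditions of step 8 and decomplexation in air should give the naphthol silyl ether F2. (NH4)2Ce(NO3)6 in MeCN/H2O at 0 °C should give the quinone silyl ether F3, and HF·pyridine in THF at 0 °C should free the carbinol F4. Acylation of F4 with (i-PrCO)2O, Et3N and DMAP in CH2Cl2 comes back to the route at 20, before step 10.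

Step 10. The acetal cleavage may stop at the mono-ether, or the Lewis acid may open the side chain by ionization of the ester or by cyclization of the alkene. The fallback changes the phenol protection to methyl ethers that are removed by oxidation in a short contact and not by a Lewis acid. It sets out from 17 and 4: commercial 1,4-dimethoxybenzene is lithiated (n-BuLi, TMEDA, Et2O), added to 4 and methylated with Me3OBF4 as in step 2 to give the carbene complex F5. Benzannulation of F5 with 17 as in step 8 should give the trimethoxynaphthol F6, and (NH4)2Ce(NO3)6 should give the 5,8-dimethoxy quinone F7. AgO with aqueous HNO3 in acetone (oxidative demethylation of the second ring) should give the naphthalenetetrone F8, and two-electron reduction with aqueous Na2S2O4 comes back to the route at 21.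

Step 5. The alkene may migrate into conjugation with the ketone before hydride transfer, or the facial selectivity of hydride transfer may be insufficient. The fallback obtains the stereocenter by resolution and not by asymmetric reduction. It sets out from 14: NaBH4, CeCl3·7H2O, MeOH, −78 °C (Luche reduction) should give the racemic silyl carbinol F9, and K2CO3 in MeOH the racemic alkynol F10. Lipase from Burkholderia cepacia with vinyl acetate in t-BuOMe, run slightly beyond half conversion, is expected by the empirical size rule for lipases to acetylate the (S)-alcohol to the acetate F11 and leave the (R)-alkynol. This is separated by chromatography and comes back to the route at 16, before step 7.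

**Further compounds**

F1 | step 8 | (R)-tert-butyldimethyl[(6-methylhept-5-en-1-yn-3-yl)oxy]silane | CC(C)=CC[C@@H](O[Si](C)(C)C(C)(C)C)C#C
F2 | step 8 | (R)-2-[1-(tert-butyldimethylsilyloxy)-4-methylpent-3-en-1-yl]-4-methoxy-5,8-bis(methoxymethoxy)naphthalen-1-ol | CC(C)=CC[C@@H](O[Si](C)(C)C(C)(C)C)c1cc(OC)c2c(OCOC)ccc(OCOC)c2c1O
F3 | step 8 | (R)-2-[1-(tert-butyldimethylsilyloxy)-4-methylpent-3-en-1-yl]-5,8-bis(methoxymethoxy)naphthalene-1,4-dione | CC(C)=CC[C@@H](O[Si](C)(C)C(C)(C)C)C1=CC(=O)c2c(OCOC)ccc(OCOC)c2C1=O
F4 | step 8 | (R)-2-(1-hydroxy-4-methylpent-3-en-1-yl)-5,8-bis(methoxymethoxy)naphthalene-1,4-dione | CC(C)=CC[C@@H](O)C1=CC(=O)c2c(OCOC)ccc(OCOC)c2C1=O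
F5 | step 10 | pentacarbonyl[(2,5-dimethoxyphenyl)(methoxy)methylidene]chromium | COC(c1cc(OC)ccc1OC)=[Cr](=C=O)(=C=O)(=C=O)(=C=O)=C=O
F6 | step 10 | (R)-1-(1-hydroxy-4,5,8-trimethoxynaphthalen-2-yl)-4-methylpent-3-en-1-yl 2-methylpropanoate | CC(C)=CC[C@@H](OC(=O)C(C)C)c1cc(OC)c2c(OC)ccc(OC)c2c1O
F7 | step 10 | (R)-1-(5,8-dimethoxy-1,4-dioxo-1,4-dihydronaphthalen-2-yl)-4-methylpent-3-en-1-yl 2-methylpropanoate | CC(C)=CC[C@@H](OC(=O)C(C)C)C1=CC(=O)c2c(OC)ccc(OC)c2C1=O
F8 | step 10 | (R)-4-methyl-1-(1,4,5,8-tetraoxo-1,4,5,8-tetrahydronaphthalen-2-yl)pent-3-en-1-yl 2-methylpropanoate | CC(C)=CC[C@@H](OC(=O)C(C)C)C1=CC(=O)C2=C(C1=O)C(=O)C=CC2=O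
F9 | step 5 | racemic 6-methyl-1-(trimethylsilyl)hept-5-en-1-yn-3-ol | CC(C)=CCC(O)C#C[Si](C)(C)C
F10 | step 5 | racemic 6-methylhept-5-en-1-yn-3-ol | CC(C)=CCC(O)C#C
F11 | step 5 | (S)-6-methylhept-5-en-1-yn-3-yl acetate | CC(C)=CC[C@H](OC(C)=O)C#C
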